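Abbreviation used in names: DHB = (2S,3S)-4,7-bis(benzyloxy)-2-[3,5-bis(benzyloxy)phenyl]-3-[4-(benzyloxy)phenyl]-2,3-dihydro-1-benzofuran-5-yl.

## Structural features

The target is a 3-methoxy-4H-chromen-4-one whose benzo ring (ring A) carries hydroxyls at C5 and C7, a methyl at C6 and hydrogen at C8, and whose C2 is bonded to C5 of a 2,3-dihydrobenzofuran. The benzene ring of that bicycle (ring B) is an alkoxyhydroquinone: hydroxyls at C4 and C7, the ring oxygen on C7a, hydrogen only at C6. The dihydrofuran ring (ring D) holds the only two stereocentres, which are adjacent: C2 (3,5-dihydroxyphenyl, bonded to O1) and C3 (4-hydroxyphenyl, doubly benzylic). Both are S and the two aryl groups are trans. Fragile points are the seven phenols (above all the air-sensitive ring B hydroquinone), the benzylic C2–O1 bond (hydrogenolysis, acid ionisation) and the C3 methyl ether of the chromone, which must be the only O-methyl group present at deprotection. The difficulty is twofold: ring A is a C-methylphloroglucinol pattern in which classical closure through either ortho oxygen gives 6-methyl or 8-methyl chromones, and the trans-diaryl dihydrobenzofuran must be made as one enantiomer on a hindered 1,2,4-trioxygenated arene. The key step uses the fact that the ring A sequence C5(OH)–C6(CH3)–C7(O)–C8(H) matches C1(=O)–C2(CH3)–C3(OR)–C4(H) of a cyclobutenone atom for atom, while C8a and C4a are C6 and C5 of a 4-pyranone (ring C), so two bonds (C8–C8a, C4a–C5) build ring A with its substituents in place. Re-deriving every intermediate from the target confirmed the connectivity and the (2S,3S)-trans configuration used below; no structure needed to be changed.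

## Logic of the disconnections

35 from 34. The six benzyl–oxygen bonds are cut last. Benzyl can mask every phenol, including the C7 oxygen that arrives with the four-membered ring, and leaves in one neutral operation that spares the C3 methyl ether. The demand is that hydrogenolysis spares the benzylic C2–O1 bond and the pyranone double bond.

34 from 24 and 30. Chromone C8–C8a and C4a–C5 are cut, removing ring A as a four-carbon unit. This turns the 6-methyl/8-hydrogen question into the substitution pattern of a small ring and leaves a monocyclic pyranone. The forward step must couple at the chlorine-bearing carbon of 30 and close onto pyranone C5, so it needs a metal at C6 and hydrogen at C5. Two refinements serve it: the cyclobutenone oxygen is benzylated so that it leaves with the other five groups, and CuI is added to speed transfer from the electron-poor stannane.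

24 from 22. The C6–Sn bond is cut. Tin is installed last because a stannane would not survive the earlier palladium steps beside a halide. The demand is a base that removes the C6 proton without opening the pyranone or touching benzyl ethers.

22 from 18 and 21. The bond between pyranone C2 and benzofuran C5 is cut, separating the chiral half from a two-step achiral heterocycle. The halide sits on the pyranone, where it is activated as a vinylogous acyl halide, and boron on the electron-rich arene. The demand is coupling next to an ortho benzyloxy group under base mild enough for 21.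

21 from 20 from 19. The O–CH3 and C2–Br bonds are cut. The free enol of 19 directs halogen to C2, so bromination precedes methylation.

18 from 17. The C–B bond is cut back to C–Br, a handle that is easy to place early (para to a phenol) and inert until needed.

17 from 9 and 14. C2–C3 and O1–C2 are cut, removing ring D and both stereocentres in one operation and splitting the chiral half into two pieces of similar size. The demand is that the ylide adds through one face and that closure gives the trans ring; the bromide and benzyl ethers must tolerate carbonate.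

14 from 12 and 13, and 12 from 11 from 10. The S–benzyl bond is cut, then both ring C–S bonds, back to a commercial C2-symmetric diol. Because of the symmetry, sulfur is not a stereocentre and one salt forms. The demand is clean double inversion.

9 from 8 from 6 and 7. The C–S bond and then the aryl–carbinol C–C bond are cut. The sulfone is the storable precursor of the quinone methide. The demand is ionisation of 8 without loss of benzyl ethers.

6 from 5 from 4 from 2 from 1. The formyl C–C bond, the C–Br bond, the phenolic C–O bond (traced to an aldehyde carbon) and two O–benzyl bonds are cut. Ring B then derives from a cheap hydroquinone aldehyde, and the free phenol is used twice as director (para for bromine, ortho for formyl).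

30 from 29 from 28 from 26 from 25. The C–Cl bond, a C–H bond (hydride), the C–CH3 bond and two O–benzyl bonds are cut, back to a symmetric C4 acid. The demand is that hydride adds to the carbonyl next to the benzyloxy-bearing carbon, so that methyl ends up next to the surviving carbonyl.

## Other disconnections considered

Alternative 1: The cut is O1–C7a of ring D.
- Forward step: Ag2O would oxidise the chlorohydroquinone alcohol A1 to the quinone A2. The C2 hydroxyl then adds to C7a in a 5-exo conjugate addition and enolisation gives the dihydrobenzofurandiol A3.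
- In favour: the C7a oxygen is delivered by the side chain, so ring B can start from a plain hydroquinone without an extra oxidation. The closure forms no bond at a stereocentre, so C2 keeps its configuration; on this point it is better than any SN2 closure. The chlorine blocks C5 and later serves for coupling.
- Against: both stereocentres must already exist in open-chain A1, a hindered 1,2,2-triarylethanol with no short catalytic asymmetric entry. A2 has a doubly benzylic hydrogen on the carbon attached to the quinone and could tautomerise to a quinone methide, erasing C3. A3 is more electron-rich than A1 and may be oxidised further. A3 then needs two benzylations, and an aryl chloride is a poorer borylation partner than 17.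
- Comparison: structurally it answers a different question (how ring D closes) and leaves ring A unsolved, so it would have to be combined with the key step or a classical chromone synthesis. Mechanistically it is safer at C2 and riskier at C3. In step count it is longer by about three steps, whereas step 10 sets both centres and the ring at once.

Alternative 2: The cut is C2–C3 together with O1–C2.
- Forward step: Cs2CO3 would convert sulfone A4 into an o-quinone methide and the chiral thiolanium salt A5 into its benzylide. Conjugate addition and displacement of the sulfide by the phenoxide give bromide A6.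
- Relation to the chosen plan: this cut builds ring D, not ring A, so it does not compete with the key step. The chosen route uses it as step 10 (A4, A5 and A6 are the same compounds as 9, 14 and 17). What is weighed here is a plan in which this annulation carries the strategy and ring A comes from an arene, for example by coupling 18 with the 2-iodochromone A7.
- In favour: two bonds, one ring and both stereocentres in one step, which is more than the chosen key step achieves; it is the better step in that respect. It needs no tin and has a shorter endgame.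
- Against: A7 must come from C-methylphloroglucinol, where acylation and ring closure can involve either ortho oxygen (6-methyl or 8-methyl chromone) and the 5- and 7-oxygens must be told apart. C2 iodination of a 3-methoxychromone needs a strong base near the peri oxygen.
- Comparison: the stereochemical risk is equal, since both plans rely on this annulation. They differ only in ring A: the chosen plan fixes the positions by construction at the price of a tin reagent and an untested substrate, while this plan uses routine reactions at the price of a regiochemical separation. Step counts are about equal.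

Alternative 3: The cut removes ring B: C6–C7, C4–C5 and C3a–C4.
- Forward step: the Cr(CO)5 methoxycarbene A8 on a trans-2,3-diaryl-2,3-dihydrofuran would be heated with the 2-ethynylchromone A9. Alkyne insertion, CO insertion and electrocyclisation give the 4-hydroxy-7-methoxy arene A10.
- In favour: it is the most convergent of the four plans. It makes three C–C bonds and the hindered aryl–chromone bond without cross-coupling. The terminal alkyne should place the chromone ortho to the new hydroxyl, so regiocontrol on ring B equals that on ring A in the chosen plan.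
- Against: A8 needs an enantiopure trans-2,3-diaryl-2,3-dihydrofuran, an acid-sensitive enol ether that must be lithiated at C5 in the presence of three benzyl ethers. The alkyne of A9 is conjugated with the pyranone carbonyl, and electron-poor alkynes tend to divert chromium carbenes to furans, indenes or cyclobutenones. Stoichiometric chromium is no gain over stoichiometric tin. A10 carries a second methyl ether at C7 that must be removed beside the C3 methyl ether (oxidation to the quinone with (NH4)2Ce(NO3)6, then reduction; two more steps). A9 still needs a ring A of defined methyl position.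
- Comparison: equal in regiocontrol of the ring it builds and better in convergence; worse in unsolved sub-problems and by about two steps after the key step.

Key step: step 20

Assumption: the benzylide of 14 is taken to react through the same face as in aldehyde epoxidations with this sulfide class, where the (2S,5S)-sulfide gives (R,R)-configured epoxide carbons; that arrangement corresponds to 2S here, and the enantiomeric diol would replace 10 if the sense proved opposite.

## Route

Step 1
Reactants: 1 2,5-dihydroxybenzaldehyde
Product: 2 2,5-bis(benzyloxy)benzaldehyde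
Conditions: BnBr, K2CO3, DMF, 60 °C
Reagents that add atoms: benzyl bromide, BrCc1ccccc1
Why: Williamson ether synthesis; both phenoxides, including the hydrogen-bonded C2 one, are alkylated in DMF and the aldehyde is inert to carbonate.

Step 2
Reactants: 2 2,5-bis(benzyloxy)benzaldehyde
Product: 4 2,5-bis(benzyloxy)phenol, via aryl formate 3 (not isolated)
Conditions: mCPBA, CH2Cl2, 0 °C to rt; then K2CO3 (cat.), MeOH, rt
Reagents that add atoms: 3-chloroperoxybenzoic acid, OOC(=O)c1cccc(Cl)c1
Why: Baeyer–Villiger (Dakin-type) oxidation; the electron-rich aryl group migrates to give formate 3, and catalytic carbonate in methanol transfers the formyl group to the solvent without touching benzyl ethers.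

Step 3
Reactants: 4 2,5-bis(benzyloxy)phenol
Product: 5 2,5-bis(benzyloxy)-4-bromophenol
Conditions: NBS, CH2Cl2, −40 to 0 °C
Reagents that add atoms: N-bromosuccinimide, O=C1CCC(=O)N1Br
Why: Electrophilic aromatic bromination; the free hydroxyl directs para, to a carbon also ortho to a benzyloxy group, while the only other activated site lies between hydroxyl and benzyloxy and is more hindered.

Step 4
Reactants: 5 2,5-bis(benzyloxy)-4-bromophenol
Product: 6 3,6-bis(benzyloxy)-5-bromo-2-hydroxybenzaldehyde
Conditions: MgCl2, Et3N, (CH2O)n, MeCN, 80 °C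
Reagents that add atoms: paraformaldehyde (as formaldehyde), C=O
Why: Magnesium-mediated ortho-formylation of a phenol (Casnati–Skattebøl); the magnesium phenoxide delivers formaldehyde to the one free ortho carbon and a second formaldehyde oxidises the benzylic alkoxide by hydride transfer, with para blocked by bromine.

Step 5
Reactants: 6 3,6-bis(benzyloxy)-5-bromo-2-hydroxybenzaldehyde; 7 [4-(benzyloxy)phenyl]magnesium bromide (commercial THF solution)
Product: 8 3,6-bis(benzyloxy)-2-{[4-(benzyloxy)phenyl](hydroxy)methyl}-4-bromophenol (racemic)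
Conditions: THF, −20 °C to rt; aq. NH4Cl
Reagents that add atoms: none
Why: Grignard addition; the first equivalent of 7 forms the magnesium phenoxide and the second adds to the aldehyde, while the aryl bromide does not exchange with an arylmagnesium reagent at this temperature. The racemic carbinol centre is destroyed in step 10.

Step 6
Reactants: 8 the benzhydrol from step 5
Product: 9 3,6-bis(benzyloxy)-2-{[4-(benzyloxy)phenyl](4-methylbenzenesulfonyl)methyl}-4-bromophenol (racemic)
Conditions: p-TolSO2Na, HCO2H, THF–H2O, rt
Reagents that add atoms: sodium 4-methylbenzenesulfinate, [Na+].Cc1ccc(cc1)S([O-])=O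
Why: SN1 substitution; formic acid ionises the doubly activated benzhydrol to a cation that the sulfinate captures at sulfur, giving the thermodynamic sulfone, a bench-stable quinone methide precursor.

Step 7
Reactants: 10 (2R,5R)-hexane-2,5-diol
Product: 11 (2R,5R)-hexane-2,5-diyl dimethanesulfonate
Conditions: MsCl, Et3N, CH2Cl2, −10 to 0 °C
Reagents that add atoms: methanesulfonyl chloride, CS(Cl)(=O)=O
Why: Sulfonate ester formation; only O–S bonds form, so both carbinol carbons keep their configuration.

Step 8
Reactants: 11 (2R,5R)-hexane-2,5-diyl dimethanesulfonate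
Product: 12 (2S,5S)-2,5-dimethylthiolane
Conditions: Na2S·9H2O, DMSO, rt; distillation
Reagents that add atoms: sodium sulfide, [Na+].[Na+].[S-2]
Why: Double SN2 displacement by sulfide; each C–O bond is replaced with inversion (the second as a 5-exo-tet closure), turning the (R,R)-dimesylate into the (S,S)-thiolane, the established preparation of this sulfide class.

Step 9
Reactants: 12 (2S,5S)-2,5-dimethylthiolane; 13 3,5-bis(benzyloxy)benzyl bromide
Product: 14 (2S,5S)-1-[3,5-bis(benzyloxy)benzyl]-2,5-dimethylthiolan-1-ium trifluoromethanesulfonate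
Conditions: LiOTf, CH2Cl2–H2O, rt
Reagents that add atoms: lithium trifluoromethanesulfonate, [Li+].[O-]S(=O)(=O)C(F)(F)F
Why: S-alkylation of a sulfide by a benzylic bromide; lithium triflate replaces bromide by a non-nucleophilic counter-ion and drives the equilibrium, and C2 symmetry means sulfur is not stereogenic, so one salt forms.

Step 10
Reactants: 9 the sulfone from step 6; 14 the thiolanium triflate from step 9
Product: 17 (2S,3S)-4,7-bis(benzyloxy)-2-[3,5-bis(benzyloxy)phenyl]-3-[4-(benzyloxy)phenyl]-5-bromo-2,3-dihydro-1-benzofuran, via o-quinone methide 15 (not isolated), via sulfonium benzylide 16 (not isolated)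
Conditions: Cs2CO3, MeCN, −20 °C to rt
Reagents that add atoms: none
Why: Formal [4+1] annulation of a sulfonium ylide with an o-quinone methide (Corey–Chaykovsky type); carbonate eliminates sulfinate from 9 to give 15 and deprotonates 14 to 16, conjugate addition forms C2–C3, and the phenoxide displaces the sulfide (5-exo-tet, inversion at C2) to form O1–C2. C2 is set by the face of the benzylide left open by the two methyl groups of the C2-symmetric ring, the control element of epoxidations with such ylides, and C3 follows because addition and closure favour the two aryl groups trans.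

Step 11
Reactants: 17 the aryl bromide from step 10
Product: 18 2-(DHB)-4,4,5,5-tetramethyl-1,3,2-dioxaborolane
Conditions: B2pin2, PdCl2(dppf), KOAc, dioxane, 90 °C
Reagents that add atoms: bis(pinacolato)diboron, CC1(C)OB(OC1(C)C)B1OC(C)(C)C(C)(C)O1
Why: Miyaura borylation; oxidative addition to the aryl bromide, acetate-assisted transmetalation and reductive elimination, with neither stereocentre involved.

Step 12
Reactants: 19 3-hydroxy-4H-pyran-4-one (pyromeconic acid)
Product: 20 2-bromo-3-hydroxy-4H-pyran-4-one
Conditions: NBS, MeCN, 0 °C to rt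
Reagents that add atoms: N-bromosuccinimide, O=C1CCC(=O)N1Br
Why: Electrophilic bromination of an enol; C2 is the β-carbon of the C3 enol and the position ortho to the hydroxyl, the site at which 3-hydroxy-4-pyranones are halogenated.

Step 13
Reactants: 20 2-bromo-3-hydroxy-4H-pyran-4-one
Product: 21 2-bromo-3-methoxy-4H-pyran-4-one
Conditions: MeI, K2CO3, acetone, 50 °C
Reagents that add atoms: iodomethane, CI
Why: Williamson O-methylation of the acidic enolic hydroxyl; carbonate in acetone does not displace the vinylogous acyl bromide.

Step 14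
Reactants: 18 the boronate from step 11; 21 2-bromo-3-methoxy-4H-pyran-4-one
Product: 22 2-(DHB)-3-methoxy-4H-pyran-4-one
Conditions: Pd(OAc)2, SPhos, K3PO4, toluene–H2O, 80 °C
Reagents that add atoms: none
Why: Suzuki–Miyaura coupling; oxidative addition into the activated C2–Br bond is fast, and a bulky biarylphosphine with phosphate allows transmetalation of the ortho-substituted boronate without touching a stereocentre.

Step 15
Reactants: 22 2-(DHB)-3-methoxy-4H-pyran-4-one
Product: 24 2-(DHB)-3-methoxy-6-(tributylstannyl)-4H-pyran-4-one, via pyranonylzinc chloride 23 (not isolated)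
Conditions: TMPZnCl·LiCl (commercial THF solution), THF, 25 °C; then Bu3SnCl, 25 to 50 °C
Reagents that add atoms: tributyltin chloride, CCCC[Sn](Cl)(CCCC)CCCC
Why: Directed zincation then transmetalation to tin; the amide base removes C6–H (vinylic, next to the ring oxygen, C2 being substituted) as in the known C2 zincation of chromones and 4-pyranones, and the zinc species, which does not ring-open as lithium or magnesium analogues do, is trapped by Bu3SnCl.

Step 16
Reactants: 25 squaric acid
Product: 26 3,4-bis(benzyloxy)cyclobut-3-ene-1,2-dione (dibenzyl squarate)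
Conditions: BnOH, toluene, reflux, Dean–Stark
Reagents that add atoms: benzyl alcohol, OCc1ccccc1
Why: Self-catalysed esterification of a strongly acidic vinylogous carboxylic acid, driven by azeotropic removal of water.

Step 17
Reactants: 26 dibenzyl squarate
Product: 28 3-(benzyloxy)-4-methylcyclobut-3-ene-1,2-dione, via lithium alkoxide adduct 27 (not isolated)
Conditions: MeLi, THF, −78 °C; (CF3CO)2O, −78 °C; aq. NH4Cl
Reagents that add atoms: methyllithium, [Li]C; water, O
Why: 1,2-Addition of the organolithium to one squarate carbonyl gives 27; trifluoroacetylation, ionisation and hydrolysis on work-up transpose the oxygen function and expel benzyl alcohol, the standard route from squarates to 3-alkoxy-4-alkylcyclobutenediones.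

Step 18
Reactants: 28 3-(benzyloxy)-4-methylcyclobut-3-ene-1,2-dione
Product: 29 3-(benzyloxy)-4-hydroxy-2-methylcyclobut-2-en-1-one (racemic)
Conditions: LiAlH(OtBu)3, THF, −78 °C
Reagents that add atoms: none
Why: Chemoselective hydride reduction; the bulky, mild hydride attacks the ketone-like carbonyl next to the benzyloxy-bearing carbon, not the vinylogous ester carbonyl next to the methyl-bearing carbon. The racemic carbinol centre is lost in step 20.

Step 19
Reactants: 29 3-(benzyloxy)-4-hydroxy-2-methylcyclobut-2-en-1-one
Product: 30 3-(benzyloxy)-4-chloro-2-methylcyclobut-2-en-1-one (racemic)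
Conditions: SOCl2, pyridine, CH2Cl2, −20 to 0 °C; used at once
Reagents that add atoms: thionyl chloride, O=S(Cl)Cl
Why: Deoxychlorination through the chlorosulfite with SN2 displacement at the α-keto carbon; pyridine scavenges HCl, which would otherwise collapse the 4-hydroxy-3-alkoxycyclobutenone to a cyclobutenedione, and attack at the methyl-bearing terminus is disfavoured because it would deconjugate the enone.

Step 20
Reactants: 24 2-(DHB)-3-methoxy-6-(tributylstannyl)-4H-pyran-4-one; 30 3-(benzyloxy)-4-chloro-2-methylcyclobut-2-en-1-one
Product: 34 7-(benzyloxy)-2-(DHB)-5-hydroxy-3-methoxy-6-methyl-4H-chromen-4-one, via pyranonylcyclobutenone 31 (not isolated), via vinylketene 32 (not isolated), via cyclohexadienone tautomer 33 (not isolated)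
Conditions: PdCl2(PhCN)2 (5 mol %), tri(2-furyl)phosphine (10 mol %), CuI (10 mol %), dioxane, 50 then 100 °C
Reagents that add atoms: none
Why: The divalent palladium precatalyst is reduced in situ to zerovalent palladium, which adds to the allylic, α-keto C–Cl bond of 30; CuI-assisted transmetalation from 24 (an α-oxygenated alkenylstannane) and reductive elimination at the carbon that keeps the enone conjugated and avoids a quaternary centre give 31 and with it chromone C8–C8a. At 100 °C 31 undergoes reversible thermal conrotatory 4π ring opening, and only the rotamer with the pyranone turned inward, the (E)-vinylketene 32, can react further. Ring A then closes by thermal disrotatory 6π electrocyclisation across the ketene C=C, the enol ether C=C and pyranone C5=C6, joining the ketene carbon to C5 (chromone C4a–C5) to give 33, whose C4a hydrogen lies between two carbonyl groups and shifts to oxygen to give the chelated phenol 34. The closest known reaction type is the palladium-catalysed coupling of 4-chlorocyclobutenones with aryl, heteroaryl and alkenyl stannanes followed by thermal benzannulation to phenols; here the ene partner is a pyranone double bond outside any benzene ring, so closure costs little aromatic stabilisation. No stereocentre is formed, and the two existing ones are remote and see neither acid nor base. The selectivity needed is the placing of oxygen, methyl and hydrogen on ring A, secured by the four-membered ring itself (C1 becomes C5–OH, C2–CH3 becomes C6, C3–OBn becomes C7, C4–H becomes C8). The site of closure is secured because C5 is the only carbon next to the coupled position.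

Step 21
Reactants: 34 the hexa-O-benzyl chromone from step 20
Product: 35 2-[(2S,3S)-2-(3,5-dihydroxyphenyl)-4,7-dihydroxy-3-(4-hydroxyphenyl)-2,3-dihydro-1-benzofuran-5-yl]-5,7-dihydroxy-3-methoxy-6-methyl-4H-chromen-4-one
Conditions: H2 (1 atm), Pd/C, EtOAc–MeOH (degassed), rt; work-up under argon
Reagents that add atoms: none
Why: Catalytic hydrogenolysis of six aryl benzyl ethers; primary O-benzyl groups cleave much faster than the ring-held secondary C2–O1 ether, the pyranone double bond of flavone-type chromones is not reduced under these conditions, and neither stereocentre is touched.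

## Compound list

1 | 2,5-dihydroxybenzaldehyde | O=Cc1cc(O)ccc1O | starting material
2 | 2,5-bis(benzyloxy)benzaldehyde | O=Cc1cc(OCc2ccccc2)ccc1OCc1ccccc1 | intermediate
3 | 2,5-bis(benzyloxy)phenyl formate | O=COc1cc(OCc2ccccc2)ccc1OCc1ccccc1 | intermediate (not isolated)
4 | 2,5-bis(benzyloxy)phenol | Oc1cc(OCc2ccccc2)ccc1OCc1ccccc1 | intermediate
5 | 2,5-bis(benzyloxy)-4-bromophenol | Oc1cc(OCc2ccccc2)c(Br)cc1OCc1ccccc1 | intermediate
6 | 3,6-bis(benzyloxy)-5-bromo-2-hydroxybenzaldehyde | O=Cc1c(O)c(OCc2ccccc2)cc(Br)c1OCc1ccccc1 | intermediate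
7 | [4-(benzyloxy)phenyl]magnesium bromide | Br[Mg]c1ccc(OCc2ccccc2)cc1 | starting material
8 | 3,6-bis(benzyloxy)-2-{[4-(benzyloxy)phenyl](hydroxy)methyl}-4-bromophenol (racemic) | OC(c1ccc(OCc2ccccc2)cc1)c1c(O)c(OCc2ccccc2)cc(Br)c1OCc1ccccc1 | intermediate
9 | 3,6-bis(benzyloxy)-2-{[4-(benzyloxy)phenyl](4-methylbenzenesulfonyl)methyl}-4-bromophenol (racemic) | Cc1ccc(cc1)S(=O)(=O)C(c1ccc(OCc2ccccc2)cc1)c1c(O)c(OCc2ccccc2)cc(Br)c1OCc1ccccc1 | intermediate
10 | (2R,5R)-hexane-2,5-diol | C[C@@H](O)CC[C@@H](C)O | starting material
11 | (2R,5R)-hexane-2,5-diyl dimethanesulfonate | C[C@@H](OS(C)(=O)=O)CC[C@@H](C)OS(C)(=O)=O | intermediate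
12 | (2S,5S)-2,5-dimethylthiolane | C[C@H]1CC[C@H](C)S1 | intermediate
13 | 3,5-bis(benzyloxy)benzyl bromide | BrCc1cc(OCc2ccccc2)cc(OCc2ccccc2)c1 | starting material
14 | (2S,5S)-1-[3,5-bis(benzyloxy)benzyl]-2,5-dimethylthiolan-1-ium trifluoromethanesulfonate | C[C@H]1CC[C@H](C)[S+]1Cc1cc(OCc2ccccc2)cc(OCc2ccccc2)c1.[O-]S(=O)(=O)C(F)(F)F | intermediate
15 | 3,6-bis(benzyloxy)-2-[4-(benzyloxy)benzylidene]-4-bromocyclohexa-3,5-dien-1-one (o-quinone methide) | O=C1C(OCc2ccccc2)=CC(Br)=C(OCc2ccccc2)C1=Cc1ccc(OCc2ccccc2)cc1 | intermediate (not isolated)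
16 | (2S,5S)-1-[3,5-bis(benzyloxy)benzylidene]-2,5-dimethyl-1λ4-thiolane (sulfonium benzylide) | C[C@H]1CC[C@H](C)[S+]1[CH-]c1cc(OCc2ccccc2)cc(OCc2ccccc2)c1 | intermediate (not isolated)
17 | (2S,3S)-4,7-bis(benzyloxy)-2-[3,5-bis(benzyloxy)phenyl]-3-[4-(benzyloxy)phenyl]-5-bromo-2,3-dihydro-1-benzofuran | Brc1cc(OCc2ccccc2)c2c(c1OCc1ccccc1)[C@H](c1ccc(OCc3ccccc3)cc1)[C@@H](c1cc(OCc3ccccc3)cc(OCc3ccccc3)c1)O2 | intermediate
18 | 2-(DHB)-4,4,5,5-tetramethyl-1,3,2-dioxaborolane | CC1(C)OB(OC1(C)C)c1cc(OCc2ccccc2)c2c(c1OCc1ccccc1)[C@H](c1ccc(OCc3ccccc3)cc1)[C@@H](c1cc(OCc3ccccc3)cc(OCc3ccccc3)c1)O2 | intermediate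
19 | 3-hydroxy-4H-pyran-4-one (pyromeconic acid) | O=c1ccocc1O | starting material
20 | 2-bromo-3-hydroxy-4H-pyran-4-one | O=c1ccoc(Br)c1O | intermediate
21 | 2-bromo-3-methoxy-4H-pyran-4-one | COc1c(Br)occc1=O | intermediate
22 | 2-(DHB)-3-methoxy-4H-pyran-4-one | COc1c(-c2cc(OCc4ccccc4)c3c(c2OCc2ccccc2)[C@H](c2ccc(OCc4ccccc4)cc2)[C@@H](c2cc(OCc4ccccc4)cc(OCc4ccccc4)c2)O3)occc1=O | intermediate
23 | chloro[6-(DHB)-5-methoxy-4-oxo-4H-pyran-2-yl]zinc (LiCl complex) | COc1c(-c2cc(OCc4ccccc4)c3c(c2OCc2ccccc2)[C@H](c2ccc(OCc4ccccc4)cc2)[C@@H](c2cc(OCc4ccccc4)cc(OCc4ccccc4)c2)O3)oc([Zn]Cl)cc1=O | intermediate (not isolated)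
24 | 2-(DHB)-3-methoxy-6-(tributylstannyl)-4H-pyran-4-one | COc1c(-c2cc(OCc4ccccc4)c3c(c2OCc2ccccc2)[C@H](c2ccc(OCc4ccccc4)cc2)[C@@H](c2cc(OCc4ccccc4)cc(OCc4ccccc4)c2)O3)oc([Sn](CCCC)(CCCC)CCCC)cc1=O | intermediate
25 | squaric acid | OC1=C(O)C(=O)C1=O | starting material
26 | 3,4-bis(benzyloxy)cyclobut-3-ene-1,2-dione | O=C1C(=O)C(OCc2ccccc2)=C1OCc1ccccc1 | intermediate
27 | lithium 2,3-bis(benzyloxy)-1-methyl-4-oxocyclobut-2-en-1-olate | [Li+].CC1([O-])C(OCc2ccccc2)=C(OCc2ccccc2)C1=O | intermediate (not isolated)
28 | 3-(benzyloxy)-4-methylcyclobut-3-ene-1,2-dione | CC1=C(OCc2ccccc2)C(=O)C1=O | intermediate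
29 | 3-(benzyloxy)-4-hydroxy-2-methylcyclobut-2-en-1-one (racemic) | CC1=C(OCc2ccccc2)C(O)C1=O | intermediate
30 | 3-(benzyloxy)-4-chloro-2-methylcyclobut-2-en-1-one (racemic) | CC1=C(OCc2ccccc2)C(Cl)C1=O | intermediate
31 | 2-(DHB)-6-[2-(benzyloxy)-3-methyl-4-oxocyclobut-2-en-1-yl]-3-methoxy-4H-pyran-4-one (both epimers at the new sp3 carbon) | COc1c(-c2cc(OCc4ccccc4)c3c(c2OCc2ccccc2)[C@H](c2ccc(OCc4ccccc4)cc2)[C@@H](c2cc(OCc4ccccc4)cc(OCc4ccccc4)c2)O3)oc(C2C(OCc4ccccc4)=C(C)C2=O)cc1=O | intermediate (not isolated)
32 | 2-(DHB)-6-[(1E)-2-(benzyloxy)-3-methyl-4-oxobuta-1,3-dien-1-yl]-3-methoxy-4H-pyran-4-one | COc1c(-c2cc(OCc4ccccc4)c3c(c2OCc2ccccc2)[C@H](c2ccc(OCc4ccccc4)cc2)[C@@H](c2cc(OCc4ccccc4)cc(OCc4ccccc4)c2)O3)oc(/C=C(/OCc4ccccc4)C(C)=C=O)cc1=O | intermediate (not isolated)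
33 | 7-(benzyloxy)-2-(DHB)-3-methoxy-6-methyl-4aH-chromene-4,5-dione (both epimers at C4a) | COC1=C(c2cc(OCc4ccccc4)c3c(c2OCc2ccccc2)[C@H](c2ccc(OCc4ccccc4)cc2)[C@@H](c2cc(OCc4ccccc4)cc(OCc4ccccc4)c2)O3)OC2=CC(OCc4ccccc4)=C(C)C(=O)C2C1=O | intermediate (not isolated)
34 | 7-(benzyloxy)-2-(DHB)-5-hydroxy-3-methoxy-6-methyl-4H-chromen-4-one | COc1c(-c2cc(OCc4ccccc4)c3c(c2OCc2ccccc2)[C@H](c2ccc(OCc4ccccc4)cc2)[C@@H](c2cc(OCc4ccccc4)cc(OCc4ccccc4)c2)O3)oc2cc(OCc3ccccc3)c(C)c(O)c2c1=O | intermediate
35 | 2-[(2S,3S)-2-(3,5-dihydroxyphenyl)-4,7-dihydroxy-3-(4-hydroxyphenyl)-2,3-dihydro-1-benzofuran-5-yl]-5,7-dihydroxy-3-methoxy-6-methyl-4H-chromen-4-one | COc1c(-c2cc(O)c3c(c2O)[C@H](c2ccc(O)cc2)[C@@H](c2cc(O)cc(O)c2)O3)oc2cc(O)c(C)c(O)c2c1=O | target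

## Step count and least certain steps

Total: 21 steps. Longest linear sequence: 12 steps (1, 2, 3, 4, 5, 6, 10, 11, 14, 15, 20, 21).

Step 20 (key step). The most likely failure is slow transmetalation from the hindered, electron-poor stannane, so that protodestannylation, homocoupling or thermal decay of 30 take over. Less likely are reductive elimination at the methyl-bearing end of the allyl system (leading to the regioisomeric phenol) and capture of the ketene by adventitious nucleophiles. The fallback replaces cross-coupling by carbonyl addition and thermal ring expansion. It sets out from 22 (zincated to 23 as in step 15) and from 28. Reagent 23, activated with MgCl2, is added at −40 °C to the more electrophilic carbonyl of 28 (next to the benzyloxy-bearing carbon) to give the hydroxycyclobutenone adduct F1. Heating in toluene at 110 °C under argon opens the four-membered ring with the hydroxyl turning outward and closes ring A onto pyranone C5, giving the 5,8-dihydroxychromone F2. The unchelated C8 hydroxyl is triflated selectively (PhNTf2, K2CO3, DMF) to the C8 triflate F3. Reduction (Pd(OAc)2, dppf, HCO2H, Et3N, DMF, 70 °C) returns to the route at 34. This path needs neither 29 nor 30 and so also covers a failure of step 19.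

Step 10. The most likely failure is incomplete face selection by the benzylide, or erosion of the trans preference, since the asymmetric version with a benzylic ylide is untested on quinone methides. Benzyl transfer from sulfur to the phenoxide or the sulfinate, and dimerisation of 15, may also compete. The fallback gives up asymmetric induction for resolution. It sets out from 9, which is treated under the same conditions with the achiral 1-[3,5-bis(benzyloxy)benzyl]thiolan-1-ium triflate F4 (from tetrahydrothiophene, 13 and LiOTf) to give the racemic trans-bromide F5. Preparative chromatography on a chiral stationary phase separates the (2S,3S) half, which is 17 (where the route is rejoined), from the (2R,3R)-enantiomer F6.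

Step 15. The most likely failure is incomplete transfer from zinc to tin, because the zinc reagent is a weak nucleophile; loss of tin by protonation during purification is the second concern. The fallback separates halogenation from stannylation. It sets out from 23, which is quenched with I2 (THF, 0 °C) to give the 6-iodopyranone F7. Stannylation with Bu3SnSnBu3 and Pd(PPh3)4 (toluene, 100 °C) returns to the route at 24.

Step 14. The most likely failure is protodeboronation of the electron-rich, ortho-alkoxy boronate, together with displacement of bromide from 21 by aqueous base. The fallback reverses the polarity and needs no boron. It sets out from 19 and 17. O-Methylation of 19 (MeI, K2CO3) gives 3-methoxy-4H-pyran-4-one F8. Zincation with TMPZnCl·LiCl, expected at C2 between the ring oxygen and the methoxy group, gives the pyranonylzinc chloride F9. Negishi coupling with 17 (Pd(OAc)2, SPhos, THF, 50 °C) returns to the route at 22, bypassing 18, 20 and 21.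

Step 21. The most likely failure is over-reduction (hydrogenolysis of the benzylic C2–O1 bond, or saturation of the pyranone double bond on long exposure) and air oxidation of the ring B hydroquinone during isolation. The fallback replaces hydrogenolysis by Lewis acid cleavage. It sets out from 34, which is treated with BCl3 and pentamethylbenzene (CH2Cl2, −78 °C), conditions that cleave aryl benzyl ethers in preference to aryl methyl ethers, and arrives at 35; no compound outside the list is formed (F0).

## Further compounds

F1 | step 20 | 2-(DHB)-6-[2-(benzyloxy)-1-hydroxy-3-methyl-4-oxocyclobut-2-en-1-yl]-3-methoxy-4H-pyran-4-one (both epimers at the carbinol carbon) | COc1c(-c2cc(OCc4ccccc4)c3c(c2OCc2ccccc2)[C@H](c2ccc(OCc4ccccc4)cc2)[C@@H](c2cc(OCc4ccccc4)cc(OCc4ccccc4)c2)O3)oc(C2(O)C(OCc4ccccc4)=C(C)C2=O)cc1=O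
F2 | step 20 | 7-(benzyloxy)-2-(DHB)-5,8-dihydroxy-3-methoxy-6-methyl-4H-chromen-4-one | COc1c(-c2cc(OCc4ccccc4)c3c(c2OCc2ccccc2)[C@H](c2ccc(OCc4ccccc4)cc2)[C@@H](c2cc(OCc4ccccc4)cc(OCc4ccccc4)c2)O3)oc2c(O)c(OCc3ccccc3)c(C)c(O)c2c1=O
F3 | step 20 | 7-(benzyloxy)-2-(DHB)-5-hydroxy-3-methoxy-6-methyl-4-oxo-4H-chromen-8-yl trifluoromethanesulfonate | COc1c(-c2cc(OCc4ccccc4)c3c(c2OCc2ccccc2)[C@H](c2ccc(OCc4ccccc4)cc2)[C@@H](c2cc(OCc4ccccc4)cc(OCc4ccccc4)c2)O3)oc2c(OS(=O)(=O)C(F)(F)F)c(OCc3ccccc3)c(C)c(O)c2c1=O
F4 | step 10 | 1-[3,5-bis(benzyloxy)benzyl]thiolan-1-ium trifluoromethanesulfonate | C1CC[S+](C1)Cc1cc(OCc2ccccc2)cc(OCc2ccccc2)c1.[O-]S(=O)(=O)C(F)(F)F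
F5 | step 10 | racemic trans-4,7-bis(benzyloxy)-2-[3,5-bis(benzyloxy)phenyl]-3-[4-(benzyloxy)phenyl]-5-bromo-2,3-dihydro-1-benzofuran (both enantiomers) | Brc1cc(OCc2ccccc2)c2c(c1OCc1ccccc1)[C@H](c1ccc(OCc3ccccc3)cc1)[C@@H](c1cc(OCc3ccccc3)cc(OCc3ccccc3)c1)O2.Brc1cc(OCc2ccccc2)c2c(c1OCc1ccccc1)[C@@H](c1ccc(OCc3ccccc3)cc1)[C@H](c1cc(OCc3ccccc3)cc(OCc3ccccc3)c1)O2
F6 | step 10 | (2R,3R)-4,7-bis(benzyloxy)-2-[3,5-bis(benzyloxy)phenyl]-3-[4-(benzyloxy)phenyl]-5-bromo-2,3-dihydro-1-benzofuran | Brc1cc(OCc2ccccc2)c2c(c1OCc1ccccc1)[C@@H](c1ccc(OCc3ccccc3)cc1)[C@H](c1cc(OCc3ccccc3)cc(OCc3ccccc3)c1)O2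
F7 | step 15 | 2-(DHB)-6-iodo-3-methoxy-4H-pyran-4-one | COc1c(-c2cc(OCc4ccccc4)c3c(c2OCc2ccccc2)[C@H](c2ccc(OCc4ccccc4)cc2)[C@@H](c2cc(OCc4ccccc4)cc(OCc4ccccc4)c2)O3)oc(I)cc1=O
F8 | step 14 | 3-methoxy-4H-pyran-4-one | COc1coccc1=O
F9 | step 14 | chloro(3-methoxy-4-oxo-4H-pyran-2-yl)zinc | COc1c([Zn]Cl)occc1=O
F0 | step 21 | none | none
A1 | alternative 1 | (1S,2S)-1-[3,5-bis(benzyloxy)phenyl]-2-[4-(benzyloxy)phenyl]-2-(3-chloro-2,5-dihydroxyphenyl)ethan-1-ol | Oc1cc(Cl)c(O)c(c1)[C@H](c1ccc(OCc2ccccc2)cc1)[C@H](O)c1cc(OCc2ccccc2)cc(OCc2ccccc2)c1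
A2 | alternative 1 | 2-{(1S,2S)-2-[3,5-bis(benzyloxy)phenyl]-1-[4-(benzyloxy)phenyl]-2-hydroxyethyl}-6-chlorocyclohexa-2,5-diene-1,4-dione | O=C1C=C(Cl)C(=O)C(=C1)[C@H](c1ccc(OCc2ccccc2)cc1)[C@H](O)c1cc(OCc2ccccc2)cc(OCc2ccccc2)c1
A3 | alternative 1 | (2S,3S)-2-[3,5-bis(benzyloxy)phenyl]-3-[4-(benzyloxy)phenyl]-5-chloro-2,3-dihydro-1-benzofuran-4,7-diol | Clc1cc(O)c2c(c1O)[C@H](c1ccc(OCc3ccccc3)cc1)[C@@H](c1cc(OCc3ccccc3)cc(OCc3ccccc3)c1)O2
A4 | alternative 2 | 3,6-bis(benzyloxy)-2-{[4-(benzyloxy)phenyl](4-methylbenzenesulfonyl)methyl}-4-bromophenol (racemic) | Cc1ccc(cc1)S(=O)(=O)C(c1ccc(OCc2ccccc2)cc1)c1c(O)c(OCc2ccccc2)cc(Br)c1OCc1ccccc1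
A5 | alternative 2 | (2S,5S)-1-[3,5-bis(benzyloxy)benzyl]-2,5-dimethylthiolan-1-ium trifluoromethanesulfonate | C[C@H]1CC[C@H](C)[S+]1Cc1cc(OCc2ccccc2)cc(OCc2ccccc2)c1.[O-]S(=O)(=O)C(F)(F)F
A6 | alternative 2 | (2S,3S)-4,7-bis(benzyloxy)-2-[3,5-bis(benzyloxy)phenyl]-3-[4-(benzyloxy)phenyl]-5-bromo-2,3-dihydro-1-benzofuran | Brc1cc(OCc2ccccc2)c2c(c1OCc1ccccc1)[C@H](c1ccc(OCc3ccccc3)cc1)[C@@H](c1cc(OCc3ccccc3)cc(OCc3ccccc3)c1)O2
A7 | alternative 2 | 7-(benzyloxy)-5-hydroxy-2-iodo-3-methoxy-6-methyl-4H-chromen-4-one | COc1c(I)oc2cc(OCc3ccccc3)c(C)c(O)c2c1=O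
A8 | alternative 3 | pentacarbonyl{[(4R,5S)-5-[3,5-bis(benzyloxy)phenyl]-4-[4-(benzyloxy)phenyl]-4,5-dihydrofuran-2-yl](methoxy)methylidene}chromium | COC(=[Cr](=C=O)(=C=O)(=C=O)(=C=O)=C=O)C1=C[C@H](c2ccc(OCc3ccccc3)cc2)[C@@H](c2cc(OCc3ccccc3)cc(OCc3ccccc3)c2)O1
A9 | alternative 3 | 5,7-bis(benzyloxy)-2-ethynyl-3-methoxy-6-methyl-4H-chromen-4-one | COc1c(C#C)oc2cc(OCc3ccccc3)c(C)c(OCc3ccccc3)c2c1=O
A10 | alternative 3 | 5,7-bis(benzyloxy)-2-{(2S,3S)-2-[3,5-bis(benzyloxy)phenyl]-3-[4-(benzyloxy)phenyl]-4-hydroxy-7-methoxy-2,3-dihydro-1-benzofuran-5-yl}-3-methoxy-6-methyl-4H-chromen-4-one | COc1c(-c2cc(OC)c3c(c2O)[C@H](c2ccc(OCc4ccccc4)cc2)[C@@H](c2cc(OCc4ccccc4)cc(OCc4ccccc4)c2)O3)oc2cc(OCc3ccccc3)c(C)c(OCc3ccccc3)c2c1=O
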